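## Structural features

The target (C42H32O9) is an octaphenol in which an indane and a 2,3-dihydrobenzofuran are joined through one exocyclic methine carbon. Numbering used here: in the indane, C1 carries the 4-hydroxyphenyl group, C2 the 3,5-dihydroxyphenyl group, C3 is the ring carbon of the exocyclic double bond, and the resorcinol hydroxyls sit on C5 and C7. Primed numbers belong to the dihydrobenzofuran: C5' is bonded to the exocyclic =CH, C2' carries 4-hydroxyphenyl and C3' carries 3,5-dihydroxyphenyl.

The four stereocentres form two adjacent pairs, C1/C2 (1S,2S, aryl groups trans) and C2'/C3' (2R,3R, aryl groups trans). The pairs are separated by the alkene and a benzene ring, so neither can direct the other. The alkene is E, with the dihydrobenzofuranyl group on the C2 side of C3.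

Three features are fragile. Acid can move the exocyclic double bond into the ring (C2=C3), which erases C2. The C2'–O1' bond is a benzylic ether of a para-oxygenated aryl group and ionises under acid (trans is the thermodynamic arrangement). The eight phenols are oxidisable and are therefore carried as methyl ethers.

The real difficulty is C1, a diarylmethine with no neighbouring heteroatom handle, which must be set by a catalyst. After that, two enantiopure halves must be joined through a trisubstituted alkene of defined position and geometry.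

The key step uses the fact that the indane benzo ring is a 3,5-dioxygenated phenyl bonded through C3a to C3 (a carbonyl carbon at the indanone stage), with C1 bonded to C7a, the ortho carbon flanked by the C7 oxygen. The two ortho C–H bonds of a 3,5-dimethoxyphenyl carbinol are equivalent, so a metal delivered to either closes C1–C7a with the correct oxygen pattern (4,6-dimethoxy in indanone numbering). C1 keeps the descriptor S as C3 of the indanone.

## Logic of the disconnections

**25 ⇒ 24.** Eight O–CH3 bonds are cut. Free phenols would not survive the organometallic steps, and methyl is the smallest ether, which keeps the ortho C–H bonds needed in step 2 accessible. All earlier chemistry then runs on neutral ethers. The demand is a final ether cleavage that neither moves the alkene nor opens C2'–O1' irreversibly.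

**24 ⇒ 22.** Water is added back across C3=CH (C3–OH and a benzylic CH2). A tertiary alcohol is the direct product of a carbonyl addition, so position and geometry of the alkene are decided in one late step. The elimination must go toward the exocyclic CH2 under kinetic, non-acidic control and give the E isomer.

**22 ⇒ 7 + 20 (reacting as 21).** The C3–CH2 bond is cut. It is the only C–C bond between the two stereochemically independent halves and divides the skeleton into two pieces of similar size, each with one pair of adjacent stereocentres. The demand is a benzylic nucleophile that adds to an easily enolised ketone without deprotonating C2, from the face that puts OH cis to the C2 aryl group.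

**7 ⇒ 5 + 6.** The C2–aryl bond is cut. C2 is α to the carbonyl, so the bond can be made by enolate arylation, and C2 then follows C1 by thermodynamic control. Only C1 needs asymmetric catalysis. The step must stop at mono-arylation and equilibrate to trans without touching C1.

**5 ⇒ 4.** The C1–C7a bond is cut. This opens the five-membered ring to an acyclic propargylic alcohol whose own stereocentre is irrelevant. The forward step must activate an ortho C–H bond next to a methoxy group and choose the face at C1 by the catalyst alone.

**4 ⇒ 1 + 2 (via 3).** The bond between the carbinol carbon and the alkyne is cut, giving two commercial compounds. The only demand is clean 1,2-addition.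

**20 ⇒ 19 ⇒ 16 (via 17 and 18).** C–Cl is traced back to C–OH, and the C5'–CH2 bond is cut to an aryl bromide. Bromine survives the earlier Grignard, hydrazine and carbene chemistry, so the one-carbon handle can be added late. Halogen–metal exchange must outrun any deprotonation.

**16 ⇒ 15.** This is a stereochemical step: C2' is inverted by breaking and re-forming C2'–O1'. The ring-forming reaction gives the cis isomer, and C2' is the ionisable centre while C3' is not. Only C3' therefore needs catalyst control. The acid must ionise the ether without causing elimination.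

**15 ⇒ 13 (via 14).** The C2'–C3' bond is cut, C3' becoming a carbene carbon and C2' an O–CH2 group. The precursor is acyclic and achiral, and both centres arise in one bond formation. The demand is an enantioselective carbene insertion on a diazo compound made in the flask.

**13 ⇒ 10 + 6 (via 11 and 12).** The C3'–aryl bond and the C=N bond are cut. An aryl nucleophile adds to a nitrile and the nitrogen is exchanged, which avoids a separate ketone. Addition must stop at the imine stage.

**10 ⇒ 8 + 9.** The O1'–CH2 bond is cut, a simple phenol alkylation; the CH2 becomes C2'.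

## Other disconnections considered

**Alternative 1:** The cut removes the resorcinol ring of the indane altogether (C3a–C4, C4–C5, C6–C7, C7–C7a). What remains is a cyclopentene that already carries the C1 and C2 aryl groups and a protected C3 oxygen.

- Forward step: the diazomethyl ketone A2 would be irradiated. Wolff rearrangement would give a vinylketene, which would add ethoxyacetylene A3 in a [2+2] sense. The cyclobutenone would open to a dienylketene, close by 6π electrocyclisation and tautomerise to the phenol A1.
- In its favour: the oxygen pattern is built into the cascade (C7–OH from the ketene carbon, C5–OEt from the alkyne). No C–H bond next to an alkoxy group has to be activated. The key step creates no stereocentre, so it cannot fail on enantioselectivity. On these two points it is the better of the two.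
- Against it here: all stereochemical work moves into A2, a cyclopentene with three contiguous centres and no short enantioselective entry. One of those centres (C3) is a placeholder that must later be unmasked and oxidised before the union. The C1–H of A2 is both allylic and benzylic. Three kinds of oxygen protection (methyl, ethyl, silyl) must be handled.
- Comparison: structurally the chosen plan forms one bond on an intact arene where A1 needs three new C–C bonds for the same ring. Mechanistically a metal-free pericyclic cascade stands against a catalytic organometallic cascade; for the ring closure alone the two are about equal in reliability. In step count the chosen plan reaches 7 in three steps, which this alternative cannot approach.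

**Alternative 2:** The cut lies in the other half: C2'–C3' and O1'–C2' of the dihydrofuran ring.

- Forward step: a carbonate base would expel sulfinate from the sulfonyl phenol A5 and release the ortho-quinone methide A6. Deprotonated sulfonium salt A7 would add through its benzylic carbon to the methide carbon (C2'–C3'), and the phenoxide would then displace the sulfide (O1'–C2'). The product A4 is the same substance as 16.
- In its favour: the trans ring forms directly, the conditions are mild, and A5 is about two steps from a salicylaldehyde. A4 would be reached in roughly three operations where steps 4–7 need four. On step count, and on avoiding the acid epimerisation of step 7, it is the better way to 16.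
- Against it: it does not touch the indane, so the problem at C1 remains and step 2 is still needed. The chiral sulfide is used in stoichiometric amount and A7 must be prepared beforehand. Both new centres depend on face selection at a planar, short-lived quinone methide by a chiral group on the nucleophile, which is harder to predict for a semi-stabilised benzylic ylide.
- Comparison: in structure the two are equal for this fragment, since they end at the same compound. In mechanism an ionic addition–displacement that sets C3' and C2' together stands against a catalyst-bound carbene insertion that sets C3' and leaves C2' to thermodynamics. In step economy the alternative saves about one step in the fragment line but adds the preparation of A7. It would be a reasonable substitute for steps 4–7, but it cannot replace the key step.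

**Alternative 3:** The cut is the C3'–C3a' bond, seen as the result of a 1,2-aryl shift: the dihydrofuran would come from a six-membered flavanone by ring contraction.

- Forward step: the flavanone A9 would be treated with a trivalent-iodine diacetate and sulfuric acid in an orthoformate. The enol ether would take iodine at C3, the fused aryl carbon would migrate from C4 to C3 as iodine leaves, and the old carbonyl carbon would end as the methyl ester of A8, substituents trans.
- In its favour: flavanones are available in two steps from a 2-hydroxyacetophenone and an aldehyde, the reagents are cheap and metal-free, and the trans geometry is dependable because C3' is epimerisable next to the ester. On reagent cost it is the better.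
- Against it here: A8 lacks the 3,5-dioxygenated ring. The ester carbon is not part of the target and would have to be exchanged for an aryl group (hydrolysis, then decarboxylative arylation), which sets C3' later under control from C2' alone. The absolute configuration would have to sit at C2 of A9, a centre that can racemise by ring opening to the chalcone in strong acid. The mesylate would have to be changed for the protecting group used elsewhere.
- Comparison: structurally it builds the right ring with a wrong substituent, so it is further from 16 than the carbene insertion or alternative 2. Mechanistically the cationic aryl migration is robust but brings no asymmetric induction of its own. In step economy it would need about seven steps to the stage of 16 against four. It equals the chosen plan only in ending with the same 5-bromo handle for the later one-carbon homologation.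

Key step: step 2

Assumption: for the enantioselective catalyst of step 6 the ligand antipode written is the one taken to give the configuration drawn; if the sense of induction were opposite, the other antipode would be used with no other change. For step 2 the ligand antipode that delivers (S)-5 is fixed in a first screen.

Remark: species that exist only bound to a catalytic metal are described in the Why lines and are not numbered.

## Route

Step 1
Reactants: 1 4-ethynylanisole; 2 3,5-dimethoxybenzaldehyde
Product: 4 rac-1-(3,5-dimethoxyphenyl)-3-(4-methoxyphenyl)prop-2-yn-1-ol, via lithium (4-methoxyphenyl)acetylide 3 (not isolated)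
Conditions: n-BuLi, THF, −78 °C; then 2, −78 → 0 °C; H2O
Reagents that add atoms: none
Why: 1,2-Addition of an alkynyllithium to a non-enolisable aldehyde; the carbinol may be racemic because its centre is erased in step 2.

Step 2
Reactants: 4 rac-1-(3,5-dimethoxyphenyl)-3-(4-methoxyphenyl)prop-2-yn-1-ol
Product: 5 (S)-4,6-dimethoxy-3-(4-methoxyphenyl)indan-1-one
Conditions: [Rh(OH)(cod)]2 (2.5 mol %), BINAP (6 mol %; ligand antipode chosen to give (S)-5), THF, 60 °C
Reagents that add atoms: none
Why: Hydroxide/alkoxide exchange on monovalent rhodium gives the rhodium alkoxide of 4, and β-hydride elimination erases the carbinol centre and leaves an ynone bound to Rh–H. Syn-hydrorhodation of the alkyne puts hydrogen on the carbon bearing the anisyl group and rhodium on the carbon next to the carbonyl, from where a 1,4-shift carries the metal to an ortho carbon of the dimethoxyphenyl ketone (C7a of the target). The aryl–rhodium bond then adds across the enone with the aryl carbon going to the β-carbon, which forms C1–C7a and closes the five-membered ring by intramolecular 1,4-addition (formally a 5-endo-trig carbometalation); protonation of the rhodium enolate by the next molecule of 4 releases 5 and restarts the cycle. The closest known reaction type is the rhodium/bisphosphine isomerisation of racemic α-arylpropargyl alcohols to 3-substituted indan-1-ones. The single new stereocentre (C3 of 5, C1 of the target) is set in the ring-closing addition, where the chiral bisphosphine selects the face of the enone carbon; since the carbinol centre is gone by then, both enantiomers of 4 should converge on (S)-5. Regioselectivity is secured by the substrate: the two ortho C–H bonds of the 3,5-dimethoxyphenyl ring are equivalent and each gives the 4,6-dimethoxy pattern, and the anisyl ortho positions are out of reach because rhodium sits on the α-carbon, trans to the anisyl group after syn addition. Besides face selection the step needs the 1,4-shift to outrun protonation of the alkenylrhodium, which the aprotic medium favours.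

Step 3
Reactants: 5 (S)-4,6-dimethoxy-3-(4-methoxyphenyl)indan-1-one; 6 1-bromo-3,5-dimethoxybenzene
Product: 7 (2S,3S)-2-(3,5-dimethoxyphenyl)-4,6-dimethoxy-3-(4-methoxyphenyl)indan-1-one (2,3-trans)
Conditions: Pd(OAc)2 (5 mol %), P(t-Bu)3 (10 mol %), NaOt-Bu, toluene, 60 °C
Reagents that add atoms: none
Why: Palladium-catalysed ketone α-arylation (oxidative addition of 6 to zerovalent palladium, enolate binding, reductive elimination) at the only enolisable position; the acidic C2–H of the product lets the base equilibrate C2 to the trans isomer, C3 is not acidic and keeps its configuration, and the flanking C3 aryl group should hold back a second arylation.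

Step 4
Reactants: 8 5-bromo-2-hydroxybenzonitrile; 9 4-methoxybenzyl chloride
Product: 10 5-bromo-2-[(4-methoxyphenyl)methoxy]benzonitrile
Conditions: K2CO3, DMF, 60 °C
Reagents that add atoms: none
Why: Williamson ether synthesis on a phenol acidified by the ortho nitrile; the benzylic CH2 introduced here later becomes C2'.

Step 5
Reactants: 6 1-bromo-3,5-dimethoxybenzene; 10 5-bromo-2-[(4-methoxyphenyl)methoxy]benzonitrile
Product: 13 {5-bromo-2-[(4-methoxyphenyl)methoxy]phenyl}(3,5-dimethoxyphenyl)methanone hydrazone (E/Z mixture), via 3,5-dimethoxyphenylmagnesium bromide 11 (not isolated), via N–H ketimine 12 (not isolated)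
Conditions: 6, Mg, THF, reflux; then 10, CuBr (2 mol %), THF, reflux; MeOH, 0 °C; then N2H4·H2O, AcOH (cat.), EtOH, 60 °C
Reagents that add atoms: hydrazine (used as the hydrate), NN
Why: Grignard addition to a nitrile stops at the ketimine stage, methanol frees the N–H ketimine, and transimination with hydrazine (loss of ammonia) gives the hydrazone directly, which avoids the slow condensation of a hindered benzophenone; the hydrazone geometry does not matter because both isomers give the same diazo compound.

Step 6
Reactants: 13 {5-bromo-2-[(4-methoxyphenyl)methoxy]phenyl}(3,5-dimethoxyphenyl)methanone hydrazone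
Product: 15 (2S,3R)-5-bromo-3-(3,5-dimethoxyphenyl)-2-(4-methoxyphenyl)-2,3-dihydro-1-benzofuran (cis), via diaryldiazomethane 14 (not isolated)
Conditions: MnO2, CH2Cl2, 0 °C, filtration; then Rh2(R-PTAD)4 [dirhodium tetrakis((R)-2-(1-adamantyl)-2-phthalimidoacetate)] (1 mol %), CH2Cl2, −20 → 0 °C
Reagents that add atoms: none
Why: Dehydrogenation of the hydrazone gives the diaryldiazomethane, and the derived dirhodium carbene (donor/donor type) undergoes intramolecular 1,5 C–H insertion into the ether CH2, which is activated by oxygen and the anisyl group; the chiral carboxylate ligands set C3', and the concerted insertion should place the two aryl groups cis, as is usual for this reaction type.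

Step 7
Reactants: 15 (2S,3R)-5-bromo-3-(3,5-dimethoxyphenyl)-2-(4-methoxyphenyl)-2,3-dihydro-1-benzofuran
Product: 16 (2R,3R)-5-bromo-3-(3,5-dimethoxyphenyl)-2-(4-methoxyphenyl)-2,3-dihydro-1-benzofuran (trans)
Conditions: CF3CO2H (2 equiv), CH2Cl2, 0 °C → rt; aq NaHCO3
Reagents that add atoms: none
Why: Acid-mediated epimerisation of a 2-aryl-2,3-dihydrobenzofuran at C2': protonation of O1' and reversible heterolysis of C2'–O1' give a cation stabilised by the 4-methoxyphenyl group with the phenol still tethered, and reclosure should settle on the thermodynamic trans isomer; C3' takes no part, so its configuration from step 6 is kept and C2' becomes R.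

Step 8
Reactants: 16 (2R,3R)-5-bromo-3-(3,5-dimethoxyphenyl)-2-(4-methoxyphenyl)-2,3-dihydro-1-benzofuran
Product: 19 [(2R,3R)-3-(3,5-dimethoxyphenyl)-2-(4-methoxyphenyl)-2,3-dihydro-1-benzofuran-5-yl]methanol, via 5-lithio-dihydrobenzofuran 17 (not isolated), via dihydrobenzofuran-5-carbaldehyde 18 (not isolated)
Conditions: n-BuLi, THF, −78 °C; DMF, −78 → 0 °C; then MeOH, NaBH4, 0 °C
Reagents that add atoms: N,N-dimethylformamide, CN(C)C=O
Why: Bromine–lithium exchange, Bouveault formylation of the aryllithium and borohydride reduction in the same flask; exchange at −78 °C is faster than any deprotonation, and neither stereocentre is involved.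

Step 9
Reactants: 19 [(2R,3R)-3-(3,5-dimethoxyphenyl)-2-(4-methoxyphenyl)-2,3-dihydro-1-benzofuran-5-yl]methanol
Product: 20 (2R,3R)-5-(chloromethyl)-3-(3,5-dimethoxyphenyl)-2-(4-methoxyphenyl)-2,3-dihydro-1-benzofuran
Conditions: SOCl2, pyridine, CH2Cl2, 0 °C
Reagents that add atoms: thionyl chloride, O=S(Cl)Cl
Why: Deoxychlorination of a 4-alkoxybenzylic alcohol with thionyl chloride; pyridine takes up the hydrogen chloride so that the acid-sensitive C2'–O1' bond is not exposed, and the reactive chloride is used at once.

Step 10
Reactants: 20 (2R,3R)-5-(chloromethyl)-3-(3,5-dimethoxyphenyl)-2-(4-methoxyphenyl)-2,3-dihydro-1-benzofuran; 7 (2S,3S)-2-(3,5-dimethoxyphenyl)-4,6-dimethoxy-3-(4-methoxyphenyl)indan-1-one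
Product: 22 (1R,2S,3S)-1-{[(2R,3R)-3-(3,5-dimethoxyphenyl)-2-(4-methoxyphenyl)-2,3-dihydro-1-benzofuran-5-yl]methyl}-2-(3,5-dimethoxyphenyl)-4,6-dimethoxy-3-(4-methoxyphenyl)indan-1-ol (hydroxyl cis to the C2 aryl group), via dihydrobenzofuranylmethylmagnesium chloride 21 (not isolated)
Conditions: 20, Mg (activated), THF, 0 °C, slow addition; then added to 7 (1.2 equiv) premixed with anhydrous CeCl3, THF, −78 → 0 °C; H2O
Reagents that add atoms: none
Why: Grignard formation from a 4-alkoxybenzylic chloride followed by CeCl3-promoted 1,2-addition to an enolisable ketone, cerium favouring addition over proton transfer from C2; the nucleophile should approach anti to the neighbouring C2 aryl group, which places OH cis to that aryl, and any C2 epimerisation through stray enolate returns to trans.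

Step 11
Reactants: 22 the tertiary alcohol of step 10
Product: 24 (2R,3R)-5-{(E)-[(2S,3S)-2-(3,5-dimethoxyphenyl)-4,6-dimethoxy-3-(4-methoxyphenyl)-2,3-dihydro-1H-inden-1-ylidene]methyl}-3-(3,5-dimethoxyphenyl)-2-(4-methoxyphenyl)-2,3-dihydro-1-benzofuran, via tertiary sulfamate ester 23 (not isolated)
Conditions: Burgess reagent (methyl N-(triethylammoniosulfonyl)carbamate), toluene, rt → 50 °C
Reagents that add atoms: none
Why: Burgess dehydration through intramolecular syn elimination of the sulfamate ester; the ring C2–H is anti to the leaving group (OH cis to the C2 aryl), so only a hydrogen of the benzylic CH2 can be reached and the exocyclic alkene should form under kinetic, non-acidic control, with the E geometry favoured because the aryl group avoids the peri C–H of the benzo ring in the cyclic transition state.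

Step 12
Reactants: 24 the octamethyl ether of step 11
Product: 25 (1E,2S,3S)-2-(3,5-dihydroxyphenyl)-1-{[(2R,3R)-3-(3,5-dihydroxyphenyl)-2-(4-hydroxyphenyl)-2,3-dihydro-1-benzofuran-5-yl]methylidene}-3-(4-hydroxyphenyl)-2,3-dihydro-1H-indene-4,6-diol (CNP0184753.1)
Conditions: BBr3 (excess), CH2Cl2, −78 → 20 °C; MeOH then aq NaHCO3, 0 °C
Reagents that add atoms: none
Why: Lewis-acid cleavage of aryl methyl ethers (bromide attacks methyl of the boron-complexed ether), a reaction with precedent on exocyclic-alkene indanes and on 2,3-diaryl-dihydrobenzofurans of this family when run cold and quenched into base; no stereocentre is touched, and C2' is already in its thermodynamic configuration should it ionise.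

## Compound list

1 | 4-ethynylanisole | COc1ccc(C#C)cc1 | starting material
2 | 3,5-dimethoxybenzaldehyde | COc1cc(C=O)cc(OC)c1 | starting material
3 | lithium (4-methoxyphenyl)acetylide | COc1ccc(C#C[Li])cc1 | intermediate
4 | rac-1-(3,5-dimethoxyphenyl)-3-(4-methoxyphenyl)prop-2-yn-1-ol | COc1ccc(C#CC(O)c2cc(OC)cc(OC)c2)cc1 | intermediate
5 | (S)-4,6-dimethoxy-3-(4-methoxyphenyl)indan-1-one | COc1ccc([C@H]2c3c(OC)cc(OC)cc3C(=O)C2)cc1 | intermediate
6 | 1-bromo-3,5-dimethoxybenzene | COc1cc(Br)cc(OC)c1 | starting material
7 | (2S,3S)-2-(3,5-dimethoxyphenyl)-4,6-dimethoxy-3-(4-methoxyphenyl)indan-1-one | COc1ccc([C@H]2c3c(OC)cc(OC)cc3C(=O)[C@@H]2c2cc(OC)cc(OC)c2)cc1 | intermediate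
8 | 5-bromo-2-hydroxybenzonitrile | N#Cc1cc(Br)ccc1O | starting material
9 | 4-methoxybenzyl chloride | COc1ccc(CCl)cc1 | starting material
10 | 5-bromo-2-[(4-methoxyphenyl)methoxy]benzonitrile | COc1ccc(COc2ccc(Br)cc2C#N)cc1 | intermediate
11 | 3,5-dimethoxyphenylmagnesium bromide | COc1cc([Mg]Br)cc(OC)c1 | intermediate
12 | {5-bromo-2-[(4-methoxyphenyl)methoxy]phenyl}(3,5-dimethoxyphenyl)methanimine | COc1ccc(COc2ccc(Br)cc2C(=N)c2cc(OC)cc(OC)c2)cc1 | intermediate
13 | {5-bromo-2-[(4-methoxyphenyl)methoxy]phenyl}(3,5-dimethoxyphenyl)methanone hydrazone (E/Z mixture) | COc1ccc(COc2ccc(Br)cc2C(=NN)c2cc(OC)cc(OC)c2)cc1 | intermediate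
14 | 4-bromo-2-[diazo(3,5-dimethoxyphenyl)methyl]-1-[(4-methoxyphenyl)methoxy]benzene | COc1ccc(COc2ccc(Br)cc2C(=[N+]=[N-])c2cc(OC)cc(OC)c2)cc1 | intermediate
15 | (2S,3R)-5-bromo-3-(3,5-dimethoxyphenyl)-2-(4-methoxyphenyl)-2,3-dihydro-1-benzofuran (cis) | Brc1ccc2c(c1)[C@@H](c1cc(OC)cc(OC)c1)[C@@H](c1ccc(OC)cc1)O2 | intermediate
16 | (2R,3R)-5-bromo-3-(3,5-dimethoxyphenyl)-2-(4-methoxyphenyl)-2,3-dihydro-1-benzofuran (trans) | Brc1ccc2c(c1)[C@@H](c1cc(OC)cc(OC)c1)[C@H](c1ccc(OC)cc1)O2 | intermediate
17 | [(2R,3R)-3-(3,5-dimethoxyphenyl)-2-(4-methoxyphenyl)-2,3-dihydro-1-benzofuran-5-yl]lithium | [Li]c1ccc2c(c1)[C@@H](c1cc(OC)cc(OC)c1)[C@H](c1ccc(OC)cc1)O2 | intermediate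
18 | (2R,3R)-3-(3,5-dimethoxyphenyl)-2-(4-methoxyphenyl)-2,3-dihydro-1-benzofuran-5-carbaldehyde | O=Cc1ccc2c(c1)[C@@H](c1cc(OC)cc(OC)c1)[C@H](c1ccc(OC)cc1)O2 | intermediate
19 | [(2R,3R)-3-(3,5-dimethoxyphenyl)-2-(4-methoxyphenyl)-2,3-dihydro-1-benzofuran-5-yl]methanol | OCc1ccc2c(c1)[C@@H](c1cc(OC)cc(OC)c1)[C@H](c1ccc(OC)cc1)O2 | intermediate
20 | (2R,3R)-5-(chloromethyl)-3-(3,5-dimethoxyphenyl)-2-(4-methoxyphenyl)-2,3-dihydro-1-benzofuran | ClCc1ccc2c(c1)[C@@H](c1cc(OC)cc(OC)c1)[C@H](c1ccc(OC)cc1)O2 | intermediate
21 | {[(2R,3R)-3-(3,5-dimethoxyphenyl)-2-(4-methoxyphenyl)-2,3-dihydro-1-benzofuran-5-yl]methyl}magnesium chloride | Cl[Mg]Cc1ccc2c(c1)[C@@H](c1cc(OC)cc(OC)c1)[C@H](c1ccc(OC)cc1)O2 | intermediate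
22 | (1R,2S,3S)-1-{[(2R,3R)-3-(3,5-dimethoxyphenyl)-2-(4-methoxyphenyl)-2,3-dihydro-1-benzofuran-5-yl]methyl}-2-(3,5-dimethoxyphenyl)-4,6-dimethoxy-3-(4-methoxyphenyl)indan-1-ol | COc1ccc([C@H]2c3c(OC)cc(OC)cc3[C@@](O)(Cc3ccc4c(c3)[C@@H](c3cc(OC)cc(OC)c3)[C@H](c3ccc(OC)cc3)O4)[C@@H]2c2cc(OC)cc(OC)c2)cc1 | intermediate
23 | triethylammonium N-(methoxycarbonyl)sulfamate ester of 22 | COc1ccc([C@H]2c3c(OC)cc(OC)cc3[C@@](OS(=O)(=O)[N-]C(=O)OC)(Cc3ccc4c(c3)[C@@H](c3cc(OC)cc(OC)c3)[C@H](c3ccc(OC)cc3)O4)[C@@H]2c2cc(OC)cc(OC)c2)cc1.CC[NH+](CC)CC | intermediate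
24 | (2R,3R)-5-{(E)-[(2S,3S)-2-(3,5-dimethoxyphenyl)-4,6-dimethoxy-3-(4-methoxyphenyl)-2,3-dihydro-1H-inden-1-ylidene]methyl}-3-(3,5-dimethoxyphenyl)-2-(4-methoxyphenyl)-2,3-dihydro-1-benzofuran | COc1ccc([C@H]2c3c(OC)cc(OC)cc3/C(=C/c3ccc4c(c3)[C@@H](c3cc(OC)cc(OC)c3)[C@H](c3ccc(OC)cc3)O4)[C@@H]2c2cc(OC)cc(OC)c2)cc1 | intermediate
25 | (1E,2S,3S)-2-(3,5-dihydroxyphenyl)-1-{[(2R,3R)-3-(3,5-dihydroxyphenyl)-2-(4-hydroxyphenyl)-2,3-dihydro-1-benzofuran-5-yl]methylidene}-3-(4-hydroxyphenyl)-2,3-dihydro-1H-indene-4,6-diol | Oc1ccc([C@H]2c3c(O)cc(O)cc3/C(=C/c3ccc4c(c3)[C@@H](c3cc(O)cc(O)c3)[C@H](c3ccc(O)cc3)O4)[C@@H]2c2cc(O)cc(O)c2)cc1 | target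

## Step count and least certain steps

Total: 12 steps. Longest linear sequence: 9 steps (8 → 10 → 13 → 15 → 16 → 19 → 20 → 22 → 24 → 25); the indanone branch (steps 1–3) joins at step 10.

**Step 2 (key step).**
- What may go wrong: protonation of the alkenylrhodium before the 1,4-shift, because the ortho C–H lies between the carbonyl-bearing carbon and a methoxy group; this would end in open-chain isomerisation. Face selection in the ring closure may also be insufficient. One enantiomer of the carbinol may turn over slowly on the chiral catalyst, leaving conversion incomplete.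
- Fallback, from 2 back to 5: bromination of 2 (N-bromosuccinimide, MeCN) would give 2-bromo-3,5-dimethoxybenzaldehyde F1. Addition of the acetylide 3 would give the bromo propargylic alcohol F2. Ruthenium-catalysed redox isomerisation ((indenyl)RuCl(PPh3)2, In(OTf)3, camphorsulfonic acid, THF, reflux) would give the 2'-bromochalcone F3. Enantioselective reductive Heck cyclisation (Pd(OAc)2, (R)-3,5-Xyl-MeO-BIPHEP, 1,8-bis(dimethylamino)naphthalene, DMF, 100 °C) would then close the same C1–C7a bond from a preformed aryl–palladium and return to 5.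

**Step 10.**
- What may go wrong: Wurtz-type homocoupling during magnesium insertion into the reactive benzylic chloride; proton transfer from C2–H of the ketone to the benzylic nucleophile in place of addition; attack from the face syn to the C2 aryl group, which would weaken the stereochemical basis of step 11.
- Fallback, from 7 and 16 back to 24 (bypassing steps 8–11): boron-Wittig olefination of 7 (bis[(pinacolato)boryl]methane, lithium 2,2,6,6-tetramethylpiperidide, THF, −78 °C → rt) would give the (E)-alkenyl pinacol boronate F4 with boron on the C2 side. Suzuki–Miyaura coupling of F4 with 16 (PdCl2(dppf), K3PO4, dioxane–water, 80 °C) would give 24 with retention of alkene geometry. No benzylic organometallic and no dehydration are then needed.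

**Step 11.**
- What may go wrong: ionisation of the sulfamate to the tertiary benzylic cation and loss of the C2 proton, which would place the double bond in the ring and erase C2; incomplete E/Z selection.
- Fallback, from 7 and 20 back to 24, using a Ramberg–Bäcklund olefination that fixes the alkene position. Reduction of 7 (NaBH4, MeOH–THF, 0 °C) would give the indanol F5. ZnI2-mediated substitution with thioacetic acid through the benzylic cation would give the indanyl thioacetate F6. K2CO3 in MeOH in the presence of 20 would free the thiolate and alkylate it to the sulfide F7. Oxidation (m-chloroperbenzoic acid, NaHCO3, CH2Cl2, 0 °C) would give the sulfone F8. KOH, CCl4 and t-BuOH would then effect α-chlorination, episulfone formation and loss of sulfur dioxide to give 24.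

**Step 12.**
- What may go wrong: migration of the double bond into the five-membered ring under the hydrogen bromide formed on quenching; incomplete cleavage of eight ethers; ionisation at C2' followed by capture of the cation by a neighbouring arene.
- Fallback, from 7 and 16 back to 25, exchanging the protecting groups before the alkene exists. Demethylation of 7 with BBr3 would give the pentaphenol indanone F9, and silylation (i-Pr3SiCl, imidazole, DMF) its pentakis(triisopropylsilyl) ether F10. Demethylation of 16 would likewise give the triphenol bromide F11 and then the tris(silyl) bromide F12. F12 would be taken through the operations of steps 8 and 9 to the silylated benzylic alcohol F13 and the silylated benzylic chloride F14. Coupling with F10 as in step 10 would give the octasilyl tertiary alcohol F15, and dehydration as in step 11 the octasilyl alkene F16. Buffered fluoride (n-Bu4NF, AcOH, THF, 0 °C) would then release 25 without acid.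

## Further compounds

F1 | step 2 | 2-bromo-3,5-dimethoxybenzaldehyde | O=Cc1cc(OC)cc(OC)c1Br
F2 | step 2 | rac-1-(2-bromo-3,5-dimethoxyphenyl)-3-(4-methoxyphenyl)prop-2-yn-1-ol | COc1ccc(C#CC(O)c2cc(OC)cc(OC)c2Br)cc1
F3 | step 2 | (E)-1-(2-bromo-3,5-dimethoxyphenyl)-3-(4-methoxyphenyl)prop-2-en-1-one | COc1ccc(/C=C/C(=O)c2cc(OC)cc(OC)c2Br)cc1
F4 | step 10 | 2-{(E)-[(2S,3S)-2-(3,5-dimethoxyphenyl)-4,6-dimethoxy-3-(4-methoxyphenyl)-2,3-dihydro-1H-inden-1-ylidene]methyl}-4,4,5,5-tetramethyl-1,3,2-dioxaborolane | COc1ccc([C@H]2c3c(OC)cc(OC)cc3/C(=C/B3OC(C)(C)C(C)(C)O3)[C@@H]2c2cc(OC)cc(OC)c2)cc1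
F5 | step 11 | (1R,2S,3S)-2-(3,5-dimethoxyphenyl)-4,6-dimethoxy-3-(4-methoxyphenyl)indan-1-ol | COc1ccc([C@H]2c3c(OC)cc(OC)cc3[C@H](O)[C@@H]2c2cc(OC)cc(OC)c2)cc1
F6 | step 11 | S-[(1S,2S,3S)-2-(3,5-dimethoxyphenyl)-4,6-dimethoxy-3-(4-methoxyphenyl)indan-1-yl] ethanethioate | COc1ccc([C@H]2c3c(OC)cc(OC)cc3[C@@H](SC(C)=O)[C@@H]2c2cc(OC)cc(OC)c2)cc1
F7 | step 11 | (2R,3R)-5-({[(1S,2S,3S)-2-(3,5-dimethoxyphenyl)-4,6-dimethoxy-3-(4-methoxyphenyl)indan-1-yl]sulfanyl}methyl)-3-(3,5-dimethoxyphenyl)-2-(4-methoxyphenyl)-2,3-dihydro-1-benzofuran | COc1ccc([C@H]2c3c(OC)cc(OC)cc3[C@@H](SCc3ccc4c(c3)[C@@H](c3cc(OC)cc(OC)c3)[C@H](c3ccc(OC)cc3)O4)[C@@H]2c2cc(OC)cc(OC)c2)cc1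
F8 | step 11 | (2R,3R)-5-({[(1S,2S,3S)-2-(3,5-dimethoxyphenyl)-4,6-dimethoxy-3-(4-methoxyphenyl)indan-1-yl]sulfonyl}methyl)-3-(3,5-dimethoxyphenyl)-2-(4-methoxyphenyl)-2,3-dihydro-1-benzofuran | COc1ccc([C@H]2c3c(OC)cc(OC)cc3[C@@H](S(=O)(=O)Cc3ccc4c(c3)[C@@H](c3cc(OC)cc(OC)c3)[C@H](c3ccc(OC)cc3)O4)[C@@H]2c2cc(OC)cc(OC)c2)cc1
F9 | step 12 | (2S,3S)-2-(3,5-dihydroxyphenyl)-4,6-dihydroxy-3-(4-hydroxyphenyl)indan-1-one | Oc1ccc([C@H]2c3c(O)cc(O)cc3C(=O)[C@@H]2c2cc(O)cc(O)c2)cc1
F10 | step 12 | pentakis(triisopropylsilyl) ether of F9 | CC(C)[Si](C(C)C)(C(C)C)Oc1ccc([C@H]2c3c(O[Si](C(C)C)(C(C)C)C(C)C)cc(O[Si](C(C)C)(C(C)C)C(C)C)cc3C(=O)[C@@H]2c2cc(O[Si](C(C)C)(C(C)C)C(C)C)cc(O[Si](C(C)C)(C(C)C)C(C)C)c2)cc1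
F11 | step 12 | 5-[(2R,3R)-5-bromo-2-(4-hydroxyphenyl)-2,3-dihydro-1-benzofuran-3-yl]benzene-1,3-diol | Brc1ccc2c(c1)[C@@H](c1cc(O)cc(O)c1)[C@H](c1ccc(O)cc1)O2
F12 | step 12 | tris(triisopropylsilyl) ether of F11 | Brc1ccc2c(c1)[C@@H](c1cc(O[Si](C(C)C)(C(C)C)C(C)C)cc(O[Si](C(C)C)(C(C)C)C(C)C)c1)[C@H](c1ccc(O[Si](C(C)C)(C(C)C)C(C)C)cc1)O2
F13 | step 12 | [(2R,3R)-3-{3,5-bis[(triisopropylsilyl)oxy]phenyl}-2-{4-[(triisopropylsilyl)oxy]phenyl}-2,3-dihydro-1-benzofuran-5-yl]methanol | OCc1ccc2c(c1)[C@@H](c1cc(O[Si](C(C)C)(C(C)C)C(C)C)cc(O[Si](C(C)C)(C(C)C)C(C)C)c1)[C@H](c1ccc(O[Si](C(C)C)(C(C)C)C(C)C)cc1)O2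
F14 | step 12 | (2R,3R)-5-(chloromethyl)-3-{3,5-bis[(triisopropylsilyl)oxy]phenyl}-2-{4-[(triisopropylsilyl)oxy]phenyl}-2,3-dihydro-1-benzofuran | ClCc1ccc2c(c1)[C@@H](c1cc(O[Si](C(C)C)(C(C)C)C(C)C)cc(O[Si](C(C)C)(C(C)C)C(C)C)c1)[C@H](c1ccc(O[Si](C(C)C)(C(C)C)C(C)C)cc1)O2
F15 | step 12 | octakis(triisopropylsilyl) analogue of 22 | CC(C)[Si](C(C)C)(C(C)C)Oc1ccc([C@H]2c3c(O[Si](C(C)C)(C(C)C)C(C)C)cc(O[Si](C(C)C)(C(C)C)C(C)C)cc3[C@@](O)(Cc3ccc4c(c3)[C@@H](c3cc(O[Si](C(C)C)(C(C)C)C(C)C)cc(O[Si](C(C)C)(C(C)C)C(C)C)c3)[C@H](c3ccc(O[Si](C(C)C)(C(C)C)C(C)C)cc3)O4)[C@@H]2c2cc(O[Si](C(C)C)(C(C)C)C(C)C)cc(O[Si](C(C)C)(C(C)C)C(C)C)c2)cc1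
F16 | step 12 | octakis(triisopropylsilyl) analogue of 24 | CC(C)[Si](C(C)C)(C(C)C)Oc1ccc([C@H]2c3c(O[Si](C(C)C)(C(C)C)C(C)C)cc(O[Si](C(C)C)(C(C)C)C(C)C)cc3/C(=C/c3ccc4c(c3)[C@@H](c3cc(O[Si](C(C)C)(C(C)C)C(C)C)cc(O[Si](C(C)C)(C(C)C)C(C)C)c3)[C@H](c3ccc(O[Si](C(C)C)(C(C)C)C(C)C)cc3)O4)[C@@H]2c2cc(O[Si](C(C)C)(C(C)C)C(C)C)cc(O[Si](C(C)C)(C(C)C)C(C)C)c2)cc1
A1 | alternative 1 | (1S,2S)-3-(tert-butyldimethylsilyloxy)-2-(3,5-dimethoxyphenyl)-5-ethoxy-7-hydroxy-1-(4-methoxyphenyl)indane (target numbering) | CCOc1cc(O)c2c(c1)[C@H](O[Si](C)(C)C(C)(C)C)[C@H](c1cc(OC)cc(OC)c1)[C@H]2c1ccc(OC)cc1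
A2 | alternative 1 | 2-diazo-1-[5-(tert-butyldimethylsilyloxy)-4-(3,5-dimethoxyphenyl)-3-(4-methoxyphenyl)cyclopent-1-en-1-yl]ethanone (3,4-trans, 4,5-cis, configured as in A1) | [N-]=[N+]=CC(=O)C1=C[C@H](c2ccc(OC)cc2)[C@@H](c2cc(OC)cc(OC)c2)[C@H]1O[Si](C)(C)C(C)(C)C
A3 | alternative 1 | ethoxyacetylene | CCOC#C
A4 | alternative 2 | (2R,3R)-5-bromo-3-(3,5-dimethoxyphenyl)-2-(4-methoxyphenyl)-2,3-dihydro-1-benzofuran | Brc1ccc2c(c1)[C@@H](c1cc(OC)cc(OC)c1)[C@H](c1ccc(OC)cc1)O2
A5 | alternative 2 | rac-4-bromo-2-[(3,5-dimethoxyphenyl)(4-methylbenzenesulfonyl)methyl]phenol | Cc1ccc(cc1)S(=O)(=O)C(c1cc(OC)cc(OC)c1)c1cc(Br)ccc1O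
A6 | alternative 2 | 4-bromo-6-[(3,5-dimethoxyphenyl)methylidene]cyclohexa-2,4-dien-1-one | O=C1C=CC(Br)=CC1=Cc1cc(OC)cc(OC)c1
A7 | alternative 2 | (2R,5R)-1-[(4-methoxyphenyl)methyl]-2,5-dimethylthiolan-1-ium tetrafluoroborate | C[C@@H]1CC[C@@H](C)[S+]1Cc1ccc(OC)cc1.F[B-](F)(F)F
A8 | alternative 3 | methyl (2R,3R)-5-bromo-2-[4-(methylsulfonyloxy)phenyl]-2,3-dihydro-1-benzofuran-3-carboxylate | Brc1ccc2c(c1)[C@@H](C(=O)OC)[C@H](c1ccc(OS(C)(=O)=O)cc1)O2
A9 | alternative 3 | 4-[(2R)-6-bromo-4-oxo-3,4-dihydro-2H-chromen-2-yl]phenyl methanesulfonate | O=C1C[C@H](c2ccc(OS(C)(=O)=O)cc2)Oc2ccc(Br)cc12
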